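The C5–C9 and C2–C3 bonds of trione ring A are disconnected, which frees the malonyl carbon C1 (bonded to C2, C9 and, through C8, to C7) from the seven-membered ketone ring. The key step re-forms both bonds in one operation: the bis(acid chloride) on C1 acylates C5 and then C3, the two α-carbons of the C4 carbonyl. This closes rings A and B and sets C1, C3 and C5. The precursor is a hydroazulenone with ring D already fused at C3–C11. Its C4 ketone is carried as an O-methyl enol ether and its C7 bears the C8(CH3)2–C1H(COCl)2 arm. Bridgehead geranylation and benzoylation finish the synthesis.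

Key step: step 12

Remarks (target numbering is used for every intermediate):
- Numbering: ring A = C1, C2, C3, C4, C5, C9; ring B = C5, C6, C7, C8, C1, C9; ring D = C3, C11, C12, C13, C14; the carbocycle of the starting ketone = C3, C4, C5, C6, C7, C10, C11.
- Structure check: the precursor and key-step product agree with the target at C7, C11 and C13 (C7 arm cis to C12, isopropyl on C13 trans to C10). Two new bonds add two rings, and the second seven-membered ring C3–C2–C1–C8–C7–C10–C11 is closed by the same C2–C3 bond as ring A. The C3 configuration of the precursor is lost and re-set in the key step, so it need not be controlled.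
- Precursor design: a free C4 ketone cannot be turned into silyl enol ethers beside two acid chlorides (a base gives a ketene at C1, and a free 1,3-diketone enol would O-acylate after the first closure). The precursor is therefore the O-methyl enol ether, and the acid chlorides are made from a dicarboxylate salt without acid or base.
- Assumption: the lithium (R,R)-amide and (S)-BINAP induce in the same sense as on 4-tert-butylcyclohexanone and cyclohept-2-enone; if not, the enantiomeric base or ligand is used.

Step 1
Reactants: 1 8-bromo-1,4-dioxaspiro[4.5]decane; 2 dimethyl isopropylidenemalonate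
Product: 5 dimethyl 2-[2-(4-oxocyclohexyl)propan-2-yl]propanedioate, via Grignard reagent 3 (not isolated), via ketal malonate 4 (not isolated)
Conditions: Mg, THF, 40 °C; then 2, CuBr·SMe2 (5 mol %), THF, −20 → 0 °C; then 2 M HCl, 23 °C
Reagents that add atoms: water, O
Why: Copper-catalysed conjugate (Michael) addition of the secondary Grignard reagent to the doubly activated alkylidenemalonate forms the C7–C8 bond and the quaternary C8, and the acidic quench hydrolyses the dioxolane; 5 is achiral.

Step 2
Reactants: 5 dimethyl 2-[2-(4-oxocyclohexyl)propan-2-yl]propanedioate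
Product: 6 dimethyl 2-{2-[(1S)-4-(trimethylsilyloxy)cyclohex-3-en-1-yl]propan-2-yl}propanedioate
Conditions: lithium (R,R)-bis(1-phenylethyl)amide (from the amine and n-BuLi), Me3SiCl present from the start, THF, −78 °C
Reagents that add atoms: chlorotrimethylsilane, C[Si](C)(C)Cl
Why: Enantioselective deprotonation of the prochiral 4-substituted cyclohexanone by a C2-symmetric chiral lithium amide with in situ silylation distinguishes the two enantiotopic α-methylene groups and so fixes C7 as (S); the shielded tert-alkylmalonate C–H should react much more slowly, and any ketene acetal is lost on work-up.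

Step 3
Reactants: 6 silyl enol ether
Product: 7 dimethyl 2-{2-[(4S)-1-(trimethylsilyloxy)bicyclo[4.1.0]heptan-4-yl]propan-2-yl}propanedioate (both cyclopropane diastereomers)
Conditions: Et2Zn, CH2I2, CH2Cl2, 0 → 23 °C
Reagents that add atoms: diiodomethane, ICI
Why: Simmons–Smith cyclopropanation (diethylzinc variant) of the electron-rich enol ether brings in the future C3; the cyclopropane configuration is irrelevant because both ring carbons become trigonal in step 4.

Step 4
Reactants: 7 siloxycyclopropane
Product: 9 dimethyl 2-{2-[(1S)-5-oxocyclohept-3-en-1-yl]propan-2-yl}propanedioate, via β-chloro ketone 8 (not isolated)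
Conditions: FeCl3, DMF, 0 → 23 °C; then NaOAc, MeOH, 65 °C
Reagents that add atoms: none
Why: Oxidative ring expansion of the siloxycyclopropane (one-electron oxidation by FeCl3 cleaves the ring-fusion bond to the β-chloro cycloheptanone), followed by acetate-induced loss of HCl, gives the C3=C11 enone without touching C7.

Step 5
Reactants: 9 enone
Product: 11 dimethyl 2-{2-[(1R)-4-oxocyclohepta-2,5-dien-1-yl]propan-2-yl}propanedioate, via silyloxydiene 10 (not isolated)
Conditions: Me3SiOTf, Et3N, CH2Cl2, 0 °C; then Pd(OAc)2, MeCN, 23 °C
Reagents that add atoms: none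
Why: Soft enolization toward α′ (C5) gives the cross-conjugated silyloxydiene, and Saegusa–Ito oxidation installs C5=C6; this removes the enolizable hydrogens at C5 so that C3 is the only alkylation site in step 7.

Step 6
Reactants: 11 cross-conjugated dienone; 12 potassium trifluoro(prop-1-en-2-yl)borate
Product: 13 dimethyl 2-{2-[(1R,6S)-4-oxo-6-(prop-1-en-2-yl)cyclohept-2-en-1-yl]propan-2-yl}propanedioate
Conditions: [Rh(cod)2]BF4 (3 mol %), (S)-BINAP, toluene–H2O, 100 °C
Reagents that add atoms: none
Why: Rhodium-catalysed asymmetric 1,4-addition of an alkenyltrifluoroborate (Hayashi–Miyaura reaction) should occur at C11, the β-carbon of the unhindered enone arm (C6 is shielded by the C7 substituent); the (S)-BINAP–rhodium alkenyl species selects the face that gives (11S), isopropenyl cis to the C7 arm, under catalyst control, and the base-free medium avoids γ-deprotonation at C7.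

Step 7
Reactants: 13 isopropenyl enone; 14 1-bromo-3-methylbut-2-ene
Product: 16 dimethyl 2-{2-[(1R,5R,6S)-5-(3-methylbut-2-en-1-yl)-4-oxo-6-(prop-1-en-2-yl)cyclohept-2-en-1-yl]propan-2-yl}propanedioate, via dilithium dienolate 15 (not isolated)
Conditions: LiN(SiMe3)2 (2.2 equiv), THF–DMPU, −78 °C; then 14, −78 → −30 °C
Reagents that add atoms: none
Why: Kinetic deprotonation of the enone at its only α′ position C3 (the hindered malonate is deprotonated too and stays an inert spectator enolate) and SN2 alkylation anti to the neighbouring isopropenyl group should give the 2,3-trans product.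

Step 8
Reactants: 16 prenylated enone
Product: 17 dimethyl 2-{2-[(1S,3S,4R)-4-(3-methylbut-2-en-1-yl)-5-oxo-3-(prop-1-en-2-yl)cycloheptyl]propan-2-yl}propanedioate
Conditions: [(Ph3P)CuH]6, H2O, toluene–THF, 23 °C
Reagents that add atoms: none
Why: Copper hydride conjugate reduction and protonation of the copper enolate remove C5=C6 chemoselectively and leave the two isolated olefins, the ketone and the esters untouched.

Step 9
Reactants: 17 diene ketone
Product: 18 trans-hydroazulenone with ring D closed (C3 R, C7 S, C11 S, C13 R; C7 malonate arm cis to C12, isopropyl trans to C10)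
Conditions: Mn(dpm)3 (10 mol %), PhSiH3, t-BuOOH, i-PrOH, 23 °C
Reagents that add atoms: none
Why: Metal hydride hydrogen atom transfer (Mukaiyama-type radical hydrofunctionalization) to the 1,1-disubstituted isopropenyl olefin gives the tertiary C12 radical, which closes ring D by 5-exo-trig attack on C13, and the new tertiary radical is reduced to isopropyl; a chair-like transition state with C11–C10, C3–C4 and the olefin pseudo-equatorial places isopropyl trans to C10 and cis to C4, as in the target.

Step 10
Reactants: 18 hydroazulenone
Product: 20 C4 methyl enol ether of 18 (drawn as the C4=C5 isomer), via dimethyl ketal 19 (not isolated)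
Conditions: HC(OMe)3, MeOH, TsOH (cat.), 23 °C; then Me3SiOTf, i-Pr2NEt, CH2Cl2, −20 → 23 °C
Reagents that add atoms: trimethyl orthoformate, COC(OC)OC
Why: Acid-catalysed ketalization and silyl triflate-mediated elimination of methanol give the enol ether that caps the C4 oxygen for step 12; both double-bond isomers and both C3 epimers are usable because they converge through the same oxocarbenium ion there.

Step 11
Reactants: 20 enol ether diester
Product: 21 dipotassium malonate of the enol ether
Conditions: KOSiMe3, THF, 23 → 60 °C; filtration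
Reagents that add atoms: potassium trimethylsilanolate, C[Si](C)(C)[O-].[K+]
Why: Anhydrous nucleophilic cleavage of both methyl esters by silanolate precipitates the dicarboxylate salt without an acidic work-up, which the enol ether would not survive.

Step 12
Reactants: 21 dipotassium malonate
Product: 24 caged trione with H at C1/C5, via bis(acid chloride) 22 (not isolated), via monocyclized enol ether 23 (not isolated)
Conditions: (COCl)2 (2.05 equiv), CH2Cl2, −40 °C; then 0.01 M, 23 → 40 °C; aq NaHCO3
Reagents that add atoms: none
Why: Proposed new method: oxalyl chloride converts the salt into bis(acid chloride) 22 without acid or base; the enol ether carbon C5 attacks one acid chloride, the C4 oxocarbenium ion loses the C3 proton to give 23, C3 attacks the second acid chloride, and chloride then dealkylates the oxocarbenium ion to the C4 ketone. The closest known reaction is the Effenberger cyclization of 1-methoxycycloalkenes with malonyl dichloride, here made intramolecular and run on a seven-membered ring. Ring B closes by a 6-(enolexo)-exo-trig acylation (C5–C9) and ring A by a 6-(enolendo)-exo-trig acylation (C2–C3), which also completes the ring C3–C2–C1–C8–C7–C10–C11. C5 and C1 are set by the tether, because C9 can reach only the face of the seven-membered ring that carries the C7 arm and C1 must turn C2 to that same face; C3 is set likewise, C2 arriving cis to C8 so that ring D becomes trans-fused whatever the C3 configuration of 22. The step needs C- rather than O-acylation and enolization toward C3 after the first closure: the O-methyl group keeps the C4 oxygen capped until both bonds exist, re-enolization toward C5 would put a double bond at a bridgehead of the bicyclo[4.3.1] intermediate, and the acid chlorides make each acylation irreversible.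

Step 13
Reactants: 24 caged trione; 25 geranyl bromide
Product: 27 5-geranyl trione, via C5-lithio trione 26 (not isolated)
Conditions: LiTMP (from 2,2,6,6-tetramethylpiperidine and n-BuLi), THF, −78 °C; then 25, −78 → 0 °C
Reagents that add atoms: none
Why: Bridgehead deprotonation between the C4 and C9 carbonyls by the hindered lithium amide should occur at C5, the less shielded bridgehead (C1 is flanked by quaternary C8), and SN2 alkylation by the allylic bromide proceeds with retention because the carbanion is held in the cage.

Step 14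
Reactants: 27 5-geranyl trione; 28 benzoyl chloride
Product: 30 CNP0155129.1 (target), via C1-lithio compound 29 (not isolated)
Conditions: LiTMP (from 2,2,6,6-tetramethylpiperidine and n-BuLi), THF, −78 °C; then 28, −78 → −20 °C
Reagents that add atoms: none
Why: A second bridgehead lithiation at C1, the only acidic position left, and C-acylation by benzoyl chloride complete the target; O-acylation would need a bridgehead enol, and the C1 configuration is fixed by the cage.

Compound list
1 | 8-bromo-1,4-dioxaspiro[4.5]decane | BrC1CCC2(CC1)OCCO2 | starting material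
2 | dimethyl 2-(propan-2-ylidene)propanedioate | COC(=O)C(=C(C)C)C(=O)OC | starting material
3 | (1,4-dioxaspiro[4.5]decan-8-yl)magnesium bromide | Br[Mg]C1CCC2(CC1)OCCO2 | intermediate
4 | dimethyl 2-[2-(1,4-dioxaspiro[4.5]decan-8-yl)propan-2-yl]propanedioate | COC(=O)C(C(=O)OC)C(C)(C)C1CCC2(CC1)OCCO2 | intermediate
5 | dimethyl 2-[2-(4-oxocyclohexyl)propan-2-yl]propanedioate | COC(=O)C(C(=O)OC)C(C)(C)C1CCC(=O)CC1 | intermediate
6 | dimethyl 2-{2-[(1S)-4-(trimethylsilyloxy)cyclohex-3-en-1-yl]propan-2-yl}propanedioate | C1C[C@H](C(C)(C)C(C(=O)OC)C(=O)OC)CC=C1O[Si](C)(C)C | intermediate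
7 | dimethyl 2-{2-[(4S)-1-(trimethylsilyloxy)bicyclo[4.1.0]heptan-4-yl]propan-2-yl}propanedioate, both cyclopropane diastereomers | C1C[C@H](C(C)(C)C(C(=O)OC)C(=O)OC)CC2CC12O[Si](C)(C)C | intermediate
8 | dimethyl 2-{2-[(1S)-3-chloro-5-oxocycloheptyl]propan-2-yl}propanedioate, both C–Cl epimers | C1C[C@H](C(C)(C)C(C(=O)OC)C(=O)OC)CC(Cl)CC1=O | intermediate
9 | dimethyl 2-{2-[(1S)-5-oxocyclohept-3-en-1-yl]propan-2-yl}propanedioate | C1C[C@H](C(C)(C)C(C(=O)OC)C(=O)OC)CC=CC1=O | intermediate
10 | dimethyl 2-{2-[(1R)-4-(trimethylsilyloxy)cyclohepta-3,5-dien-1-yl]propan-2-yl}propanedioate | C1(O[Si](C)(C)C)=CC[C@H](C(C)(C)C(C(=O)OC)C(=O)OC)CC=C1 | intermediate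
11 | dimethyl 2-{2-[(1R)-4-oxocyclohepta-2,5-dien-1-yl]propan-2-yl}propanedioate | C1=C[C@H](C(C)(C)C(C(=O)OC)C(=O)OC)CC=CC1=O | intermediate
12 | potassium trifluoro(prop-1-en-2-yl)borate | C=C(C)[B-](F)(F)F.[K+] | starting material
13 | dimethyl 2-{2-[(1R,6S)-4-oxo-6-(prop-1-en-2-yl)cyclohept-2-en-1-yl]propan-2-yl}propanedioate | C1=C[C@H](C(C)(C)C(C(=O)OC)C(=O)OC)C[C@H](C(C)=C)CC1=O | intermediate
14 | 1-bromo-3-methylbut-2-ene | CC(C)=CCBr | starting material
15 | dilithium species of 13 (C3=C4 lithium enolate and lithium malonate enolate) | C1=C[C@H](C(C)(C)C(C(=O)OC)=C(OC)O[Li])C[C@H](C(C)=C)C=C1O[Li] | intermediate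
16 | dimethyl 2-{2-[(1R,5R,6S)-5-(3-methylbut-2-en-1-yl)-4-oxo-6-(prop-1-en-2-yl)cyclohept-2-en-1-yl]propan-2-yl}propanedioate | C1=C[C@H](C(C)(C)C(C(=O)OC)C(=O)OC)C[C@H](C(C)=C)[C@@H](CC=C(C)C)C1=O | intermediate
17 | dimethyl 2-{2-[(1S,3S,4R)-4-(3-methylbut-2-en-1-yl)-5-oxo-3-(prop-1-en-2-yl)cycloheptyl]propan-2-yl}propanedioate | C1C[C@H](C(C)(C)C(C(=O)OC)C(=O)OC)C[C@H](C(C)=C)[C@@H](CC=C(C)C)C1=O | intermediate
18 | trans-fused hydroazulenone: C4 ketone, ring D on C3–C11, C12 gem-dimethyl, C13 isopropyl, C7 C(CH3)2CH(CO2Me)2 arm (3R,7S,11S,13R) | C1C[C@H](C(C)(C)C(C(=O)OC)C(=O)OC)C[C@@H]2C(C)(C)[C@@H](C(C)C)C[C@H]2C1=O | intermediate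
19 | C4 dimethyl ketal of 18 | C1C[C@H](C(C)(C)C(C(=O)OC)C(=O)OC)C[C@@H]2C(C)(C)[C@@H](C(C)C)C[C@H]2C1(OC)OC | intermediate
20 | C4 methyl enol ether of 18 (C4=C5 isomer drawn) | COC1=CC[C@H](C(C)(C)C(C(=O)OC)C(=O)OC)C[C@@H]2C(C)(C)[C@@H](C(C)C)C[C@H]21 | intermediate
21 | dipotassium malonate of the enol ether | COC1=CC[C@H](C(C)(C)C(C(=O)[O-])C(=O)[O-])C[C@@H]2C(C)(C)[C@@H](C(C)C)C[C@H]21.[K+].[K+] | intermediate
22 | key-step precursor: hydroazulenone C4 methyl enol ether with the C8–C1 malonyl dichloride arm on C7 | COC1=CC[C@H](C(C)(C)C(C(=O)Cl)C(=O)Cl)C[C@@H]2C(C)(C)[C@@H](C(C)C)C[C@H]21 | intermediate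
23 | ring B-closed intermediate: C5–C9 formed, C3=C4 methyl enol ether, C1 acid chloride | [C@@H]1(C(=O)[C@H](C(=O)Cl)C2(C)C)C[C@H]2C[C@@H]3C(C)(C)[C@@H](C(C)C)CC3=C1OC | intermediate
24 | caged trione (1-debenzoyl-5-degeranyl target), H on C1 and C5 | [C@@H]12C[C@H]3C[C@@H]4C(C)(C)[C@@H](C(C)C)C[C@]4(C1=O)C(=O)[C@@H](C2=O)C3(C)C | intermediate
25 | geranyl bromide, (2E)-1-bromo-3,7-dimethylocta-2,6-diene | CC(C)=CCC/C(C)=C/CBr | starting material
26 | C5-lithio derivative of 24 | [Li][C@@]12C[C@H]3C[C@@H]4C(C)(C)[C@@H](C(C)C)C[C@]4(C1=O)C(=O)[C@@H](C2=O)C3(C)C | intermediate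
27 | 5-geranyl trione (1-debenzoyl target) | CC(C)=CCC/C(C)=C/C[C@@]12C[C@H]3C[C@@H]4C(C)(C)[C@@H](C(C)C)C[C@]4(C1=O)C(=O)[C@@H](C2=O)C3(C)C | intermediate
28 | benzoyl chloride | O=C(Cl)c1ccccc1 | starting material
29 | C1-lithio derivative of 27 | CC(C)=CCC/C(C)=C/C[C@@]12C[C@H]3C[C@@H]4C(C)(C)[C@@H](C(C)C)C[C@]4(C1=O)C(=O)[C@@]([Li])(C2=O)C3(C)C | intermediate
30 | CNP0155129.1 | CC(C)=CCC/C(C)=C/C[C@@]12C[C@H]3C[C@@H]4C(C)(C)[C@@H](C(C)C)C[C@]4(C1=O)C(=O)[C@@](C(=O)c1ccccc1)(C2=O)C3(C)C | target

Total steps: 14. Longest linear sequence: 14 steps (from 1).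

Steps most likely to fail

Step 12 (proposed new method). Chloride may remove the O-methyl group from the oxocarbenium ion before the second bond forms, after which the freed 1,3-diketone enol O-acylates; intermolecular acylation may also compete with the closure onto the fully substituted C3.

Step 9. Hydrogen atom transfer may go to the trisubstituted prenyl olefin instead, so that one or both olefins are simply reduced, and facial control at C13 in the ring closure may be incomplete. Fallback by a thiyl radical chain: starting from 17, PhSH and AIBN in toluene at 80 °C add PhS reversibly to the terminal carbon of the isopropenyl group; the C12 radical cyclizes as in step 9 and takes hydrogen from the thiol to give the cyclized sulfide F1. Skeletal Ni in EtOH–acetone removes sulfur, turns the CH2SPh group into the second C12 methyl and returns to the route at 18.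

Step 14. C-acylation of the hindered C1 carbanion may be slow, leaving time for the base or the carbanion to attack the non-enolizable ketones and open the cage. Fallback by halogen–metal exchange and a smaller electrophile: starting from 27, LiTMP then I2 should give the bridgehead iodide F2. Exchange with i-PrMgCl·LiCl at −78 °C gives the bridgehead magnesium chloride F3, which adds to benzaldehyde to give the carbinol F4 (either epimer). Oxidation with 2-iodoxybenzoic acid in DMSO returns to the route at 30.

Further compounds
F1 | step 9 | hydroazulenone 18 with one C12 methyl as CH2SPh (both C12 epimers) | C1C[C@H](C(C)(C)C(C(=O)OC)C(=O)OC)C[C@@H]2C(C)(CSc3ccccc3)[C@@H](C(C)C)C[C@H]2C1=O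
F2 | step 14 | 1-iodo-5-geranyl trione | CC(C)=CCC/C(C)=C/C[C@@]12C[C@H]3C[C@@H]4C(C)(C)[C@@H](C(C)C)C[C@]4(C1=O)C(=O)[C@@](I)(C2=O)C3(C)C
F3 | step 14 | C1 chloromagnesium derivative of 27 | CC(C)=CCC/C(C)=C/C[C@@]12C[C@H]3C[C@@H]4C(C)(C)[C@@H](C(C)C)C[C@]4(C1=O)C(=O)[C@@]([Mg]Cl)(C2=O)C3(C)C
F4 | step 14 | 1-[hydroxy(phenyl)methyl]-5-geranyl trione (either carbinol epimer) | CC(C)=CCC/C(C)=C/C[C@@]12C[C@H]3C[C@@H]4C(C)(C)[C@@H](C(C)C)C[C@]4(C1=O)C(=O)[C@@](C(O)c1ccccc1)(C2=O)C3(C)C
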